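By 3.3 h the theta run has turned 86.7% of its substrate charge and the zeta run 74.3%, and two chemists dispute what that gap says about the order in substrate.

| setting | zeta | theta | beta | alpha | epsilon |
|---|---|---|---|---|---|
| substrate | 0.200 M | 0.100 M | 0.200 M | 0.200 M | 0.100 M |
| coupling partner | 0.220 M | 0.220 M | 0.660 M | 0.220 M | 0.660 M |
| free catalyst | 0.0160 M | 0.0160 M | 0.0160 M | 0.00800 M | 0.0160 M |
| time |  |  |  |  | 3.3 h |

| zeta run: time / h | zeta run: [product] / M | theta run: time / h | theta run: [product] / M | beta run: time / h | beta run: [product] / M | alpha run: time / h | alpha run: [product] / M |
|---|---|---|---|---|---|---|---|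
| 0.13 | 0.0059 | 0.13 | 0.0030 | 0.13 | 0.0070 | 0.13 | 0.0019 |
| 0.25 | 0.0153 | 0.25 | 0.0090 | 0.25 | 0.0159 | 0.25 | 0.0066 |
| 0.48 | 0.0302 | 0.48 | 0.0203 | 0.48 | 0.0314 | 0.48 | 0.0127 |
| 0.91 | 0.0565 | 0.91 | 0.0382 | 0.91 | 0.0572 | 0.91 | 0.0258 |
| 1.7 | 0.0974 | 1.7 | 0.0617 | 1.7 | 0.0997 | 1.7 | 0.0458 |
| 3.3 | 0.1486 | 3.3 | 0.0867 | 3.3 | 0.1529 | 3.3 | 0.0825 |

(readings scatter by 6 × 10⁻⁴ M)

1. how the opening rate goes with [substrate] round the charge of the zeta run: the exponent of the rate at two percent of substrate gone to product (one fixed amount of product, the same in the runs compared)
2. how the opening rate goes with [coupling partner] round the charge of the zeta run: the exponent of the rate at two percent of substrate gone to product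
3. product in the epsilon run at 3.3 h, as a share of the substrate charged

- Overall: substrate + coupling partner -> product, with free catalyst as catalyst.
- Constant volume, constant temperature.
- Readings of a species count what is bound in complexes too.
- An order is taken over about fifteen percent of the charge, up and down.

Substrate is the limiting reagent in the zeta run, at 0.200 M against 0.220 M of coupling partner. Both chemists set the partner aside: between 0.25 h and 0.91 h the beta run, with 3.00 times the partner, makes product at 0.0626 M/h, and the zeta run at 0.0624 M/h.

The first-order chemist takes substrate as charge less product and reads a rate constant from the theta run: 0.586 /h in that window and 0.661 /h from 1.7 h to 3.3 h. That is close to one constant, so this chemist claims an order of 1.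

The saturation chemist answers that the zeta run gives 0.382 /h in the same window, less than the theta run, whereas a first-order law demands one constant for both. This chemist writes the rate as proportional to S/(K+S), with S the substrate concentration, which makes the local order n = K/(K+S).

My own reckoning follows that form. The theta slope of 0.0442 M/h over the zeta slope gives a ratio of 0.709. Taken at the two charges, a rough step since both windows lie below them, this reads K = 0.140 M. K is the half-saturation concentration, the substrate concentration at which the rate stands at half its plateau. At the zeta charge it gives n = 0.411.

The forecast sides with saturation but reads a smaller K: “That fits saturation in substrate, with K about 0.1 M, giving a local order near 0.35.” It gives 0.35 for substrate (range 0.18 to 0.55), 0.05 for the partner, and 88.2% for the epsilon run. My n is higher than its figure.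

The simulation gives 0.43 in substrate and 0.035 in partner, with the epsilon run at 87.2%.

    free catalyst + substrate → catalyst-substrate complex (76.32 /M/h)
    catalyst-substrate complex + coupling partner → loaded catalyst (583.2 /M/h)
    loaded catalyst → product + free catalyst (9.252 /h)
    free catalyst + product ⇌ catalyst-product complex, settled at all times (4.860 /M)
    free catalyst + impurity → spent catalyst

The order at the zeta charge is below the first-order chemist's 1, and the rate of the theta run over that of the zeta run, both where two percent of the zeta substrate has turned, is 0.71. The first-order chemist keeps the end of the epsilon run: at 3.3 h about 0.01281 M of substrate is left by charge less product, and at that concentration K gives n = 0.916.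

Readings and results are calculated for an exercise, noise included.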